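## Analysis of the target

Target 34 is a 3-acyltetramic acid whose acyl carbon C9 sits on a trans-fused octalin. The carbocycle is numbered C1 (quaternary, carrying CH3 and C9), C2 (carrying the (1E,3E)-pentadienyl group), C3=C4, C4a, C5, C6 (CH3), C7, C8, C8a; ring A is C1–C2–C3=C4–C4a–C8a, ring B is C4a–C5–C6–C7–C8–C8a, and the heterocycle is N1′–C5′ with the 1-hydroxyethyl group on C5′. There are seven stereocentres: (1R,2R,4aR,6R,8aS) in the carbocycle and (5′S,1″R) in the heterocycle, the latter pair being that of L-threonine. With the face of the C8a hydrogen called "up", the C4a hydrogen is down (trans fusion), the C1 methyl is down and axial with C9 up and equatorial, the pentadienyl group on C2 is down and pseudo-equatorial (C2–H up), and the C6 methyl is down, hence axial and trans to the C4a–C4 bond. Two relations are awkward: the axial C6 methyl cannot be reached by equilibration, and the C2 and C4a hydrogens lie on opposite faces, which a triene Diels–Alder closure of ring A with an (E,E)-diene would not deliver. The tricarbonyl unit is acidic, chelating and epimerisable at C5′ under base, and the diene together with C3=C4 makes C2–H doubly allylic and sensitive to acid, radicals and oxidants. The main difficulty is the contiguous C8a–C1–C2 array around a quaternary carbon that carries a neopentyl acyl group, together with relating C6 to the ring fusion. The strategy rests on ring B: the C4a–C4 bond is trans to both the C6 methyl and the C8a–C1 bond, which is the pattern left on a 5-methylcyclohex-2-enone with its carbonyl at C8 by conjugate addition anti to the methyl and enolate alkylation anti to the new branch.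

## Retrosynthetic reasoning

**Heterocycle (C3′–C4′ and N1′–C2′).** The tetramic acid of 34 is opened at C3′–C4′ (Lacey–Dieckmann) to β-keto amide 33, and the amide bond is cut to β-keto thioester 31 and L-threonine methyl ester hydrochloride 32. Cutting here keeps the base-labile C5′ centre and the free tricarbonyl out of all earlier steps, and 32 brings both heterocycle stereocentres unchanged.

**C9–CH2 bond.** Thioester 31 is cut between C9 and the methylene to aldehyde 28 and S-tert-butyl thioacetate 29 (aldol, then oxidation of 30). A neopentyl aldehyde accepts an enolate where a neopentyl ester would not be acylated. Aldehyde 28 comes from tert-butyl ester 26 through alcohol 27.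

**C2–pentadienyl bond.** Ester 26 is cut at C2 to allylic picolinate 21 and dienyl Grignard reagent 25 (from iodide 23, from crotonaldehyde 22). An anti SN2′ substitution forms the hindered C2–C bond and places C3=C4 in the same operation. The forward step must attack C2 on the face opposite the C4–O bond, so that bond must be up and pseudo-axial.

**C4 oxygen and C2=C3 (1,3-transposition).** Picolinate 21 comes from allylic alcohol 20, the Wharton product of epoxy ketone 19, itself from enone 18 and ketone 16 (Saegusa–Ito oxidation). Axial nucleophilic epoxidation of 18 puts the oxygen on C4 on the up face, exactly what the substitution needs, and the Wharton step leaves that C–O bond untouched.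

**C1–CH3 bond.** Ketone 16 is cut to β-keto ester 15. Methylating last makes the methyl the group that enters axially; the reverse order would put C9 axial.

**C1–C2 bond (ring A).** β-Keto ester 15 is opened to diester 14 (Dieckmann). An aldol closure of the corresponding aldehyde ester was set aside, because base would enolise the aldehyde and not the ester. In 14 the tert-butyl ester can only act as the donor, so only the C1-to-C2 mode of closure is open. Diester 14 comes from aldehyde 13 and acetal 12. The tert-butyl ester is also kept because it later resists hydrazine and the organocopper reagent.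

**C8 oxygen.** Acetal 12 is the deoxygenation product of ketone 10 through tosylhydrazone 11. After this step C4a and C8a are no longer next to a carbonyl and cannot epimerise.

**C4–C4a and C1–C8a (key disconnection).** Keto ester 10 is cut into enone 5, Grignard reagent 7 and tert-butyl bromoacetate 8. One flask joins three components and relates C4a and C8a to the C6 methyl of 5 under kinetic control, which is what secures the axial methyl in the later trans-decalin.

**Precursors.** Enone 5 comes from (S)-pulegone 1 through epoxide 2 and sulfide 3 (sulfoxide 4); Grignard reagent 7 comes from bromide 6.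

## Alternatives that were turned down

**Alternative 1:** Ring B is cut at C4a–C8a and C5–C6 with the C4 ketone in the tether. The open-chain trienone A2, a vinyl ketone (C5=C4a, carbonyl C4) linked through C3–C2–C1 to the (E,E)-diene C8a=C8–C7=C6, would cyclise by intramolecular Diels–Alder reaction to keto ester A1, closing rings A and B together.
- For it: two rings, two C–C bonds and three stereocentres in one step. The (E,E)-diene geometry places the C6 methyl cis to the C8a–C1 bond as required. C1 and C2 are already present, so neither the C1 methylation nor the substitution at C2 is needed. On bonds per step it is clearly the stronger plan.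
- Against it: A2 needs the adjacent quaternary C1 and tertiary C2 centres built in an open chain, which is harder than building them on a ring. The facial bias of the cycloaddition depends on how that crowded tether folds. C4a is next to the C4 ketone in A1, so the ring fusion can equilibrate, and with the C6 methyl pseudo-axial in the trans isomer it is not clear that equilibration favours it. After the cycloaddition, hydrogenation of C7=C8, conversion of the C4 ketone into C3=C4 and elaboration of the ether into the diene still follow.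
- Comparison: the chosen route is longer, but each stereocentre is set on a ring by a well-understood kinetic preference, and the ring-fusion centres stop being epimerisable early.

**Alternative 2:** Ring A is cut at C1–C8a and C2–C3. The silyloxy diene A4 (C3=C4(OSi)–C4a=C8a on a 5-methylcyclohexene) and the (E)-enal A5 would combine in an intermolecular Diels–Alder reaction with the formyl group exo to give silyl enol ether A3.
- For it: it is the most convergent plan. The quaternary C1 and C2 form together, the dienophile geometry fixes their relation, and formyl-exo addition gives the correct C1/C8a relation. C9 arrives as the aldehyde the end game needs. On convergence and step count it is superior.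
- Against it: the only stereocentre in A4 is C6, which is 1,4-related to the new centre C8a, so its influence on the diene face is weak. The required isomer has the C6 methyl axial, that is, it arises from the less favourable approach. A trisubstituted enal is a sluggish dienophile, and the Lewis acid it needs threatens the silyl enol ether. C4a is then set by protonation next to the C4 ketone, with the same thermodynamic doubt as above.
- Comparison: the chosen route fixes the C6/C4a relation first, by 1,3-induction on a cyclohexenone, where the preference is strong.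

**Alternative 3:** Ring B is cut at C8–C8a and C4a–C5. Copper-catalysed conjugate addition of the zinc reagent A8 to one enone of the prochiral dienone A7, followed by displacement of chloride by the enolate, would give the bicyclic enone A6.
- For it: one step would make ring B and set C1, C4a and C8a, with C6 supplied by a small chiral reagent, leaving an enone ready for work at C2. On step economy it is by far the strongest of the four plans.
- Against it: the catalyst must choose one of two enantiotopic alkenes and, at the same time, the face anti to the ester and syn to the methyl at C1, two groups of similar size. The chiral reagent may be matched or mismatched with the ligand. A zinc enolate must displace a primary chloride next to a branch. The ring fusion is again next to the C4 ketone, where the axial C6 methyl may tip the equilibrium toward cis fusion.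
- Comparison: the chosen route asks for no catalyst control at all, only ring control from the chiral pool, and pays for it in steps.

Key step: step 5

Remark on the chemistry: 34 is written as one enol tautomer of the tricarbonyl unit; the tautomers interconvert and are one compound.

## Route

Step 1
Reactants: 1 (S)-(−)-pulegone
Product: 2 pulegone oxide, (6S)-2,2,6-trimethyl-1-oxaspiro[2.5]octan-4-one (epimers at the spiro carbon)
Conditions: 30% aq. H2O2, LiOH·H2O (cat.), MeOH, 0 °C to rt
Reagents that add atoms: hydrogen peroxide, OO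
Why: Weitz–Scheffer epoxidation of the tetrasubstituted enone; the new spiro centre is removed in step 2, so its configuration is irrelevant, and the C6 methyl centre is not touched.

Step 2
Reactants: 2 pulegone oxide
Product: 3 (5S)-5-methyl-2-(phenylsulfanyl)cyclohexan-1-one (C2 epimers)
Conditions: PhSH, NaH (cat.), THF, reflux
Reagents that add atoms: thiophenol, Sc1ccccc1
Why: The thiolate opens the epoxide at the carbon next to the carbonyl and the resulting tertiary alkoxide undergoes retro-aldol loss of acetone; the enolate formed deprotonates more thiol, so base is catalytic.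

Step 3
Reactants: 3 (5S)-5-methyl-2-(phenylsulfanyl)cyclohexan-1-one
Product: 5 (5S)-5-methylcyclohex-2-en-1-one, via sulfoxide 4 (not isolated)
Conditions: mCPBA, CH2Cl2, −78 °C; then CaCO3, toluene, 80 °C
Reagents that add atoms: none
Why: Sulfide oxidation and thermal syn-elimination of the β-keto sulfoxide place the alkene only between C2 and C3; the volatile enone should be distilled with care and kept from acid or base, which could move the double bond.

Step 4
Reactants: 6 2-(2-bromoethyl)-1,3-dioxolane
Product: 7 [2-(1,3-dioxolan-2-yl)ethyl]magnesium bromide (THF solution, used at once)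
Conditions: Mg turnings, THF, 25–30 °C
Reagents that add atoms: magnesium, [Mg]
Why: Grignard formation from a primary bromide; the reagent is kept at or below 30 °C and used promptly because the β-acetal Grignard reagent decomposes on heating.

Step 5
Reactants: 5 (5S)-5-methylcyclohex-2-en-1-one; 7 [2-(1,3-dioxolan-2-yl)ethyl]magnesium bromide; 8 tert-butyl bromoacetate
Product: 10 tert-butyl 2-[(1R,2S,4S)-2-[2-(1,3-dioxolan-2-yl)ethyl]-4-methyl-6-oxocyclohexyl]acetate, via bromomagnesium enolate 9 (not isolated)
Conditions: 7 (1.3 equiv), CuBr·SMe2 (10 mol %), THF, −78 to −40 °C; then HMPA, 8 (2 equiv), −40 to 0 °C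
Reagents that add atoms: none
Why: Grignard reagent 7 transmetalates to a catalytic organocopper species that adds 1,4 to enone 5 (π-complex, oxidative addition to a trivalent copper β-adduct, reductive elimination) and leaves the regiodefined bromomagnesium enolate 9, which HMPA makes nucleophilic enough for SN2 attack on bromoacetate 8 at C8a. The closest known reaction type is the tandem organocopper conjugate addition–enolate alkylation (vicinal difunctionalisation) of cyclohexenones. No ring is closed; the step forms C4–C4a and C1–C8a. C4a is controlled by the C6 methyl group: the copper reagent attacks the half-chair of 5 with the methyl pseudo-equatorial along the axial trajectory, anti to the methyl, giving the 3,5-trans adduct. C8a is controlled by the new C4a side chain: the enolate is alkylated on the face away from it, giving the 2,3-trans ketone, which is also the more stable epimer at this enolisable centre. The step needs 1,4- over 1,2-addition (secured by copper), C-alkylation of the unequilibrated enolate (secured by its regiospecific generation, a reactive α-halo ester and low temperature) and the trans,trans pattern (secured by the ring as described). The tert-butyl ester is chosen here because it directs step 10 and survives steps 14 and 17.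

Step 6
Reactants: 10 tert-butyl 2-[(1R,2S,4S)-2-[2-(1,3-dioxolan-2-yl)ethyl]-4-methyl-6-oxocyclohexyl]acetate
Product: 11 tosylhydrazone of 10, tert-butyl 2-[(1R,2S,4S)-2-[2-(1,3-dioxolan-2-yl)ethyl]-4-methyl-6-(2-tosylhydrazinylidene)cyclohexyl]acetate
Conditions: TsNHNH2, EtOH, 50 °C
Reagents that add atoms: 4-methylbenzenesulfonohydrazide, Cc1ccc(cc1)S(=O)(=O)NN
Why: Condensation of the ketone with the sulfonyl hydrazide under near-neutral conditions that leave the acetal and the tert-butyl ester intact; the sulfonylated nitrogen is too poor a nucleophile to cyclise onto the hindered ester.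

Step 7
Reactants: 11 tosylhydrazone of 10
Product: 12 tert-butyl 2-[(1R,2S,4R)-2-[2-(1,3-dioxolan-2-yl)ethyl]-4-methylcyclohexyl]acetate
Conditions: catecholborane, CHCl3, 0 °C to rt; then NaOAc·3H2O, reflux
Reagents that add atoms: none
Why: Hydroboration of the C=N bond gives the N-boryl hydrazine; acetate then triggers loss of sulfinate and the diazene loses N2, leaving C8 as CH2 without base strong enough to touch the ester. From here on C4a and C8a are no longer epimerisable.

Step 8
Reactants: 12 tert-butyl 2-[(1R,2S,4R)-2-[2-(1,3-dioxolan-2-yl)ethyl]-4-methylcyclohexyl]acetate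
Product: 13 tert-butyl 2-[(1R,2S,4R)-4-methyl-2-(3-oxopropyl)cyclohexyl]acetate
Conditions: PPTS (cat.), acetone–H2O, reflux
Reagents that add atoms: water, O
Why: Mild acid-catalysed acetal hydrolysis; a tert-butyl ester is cleaved only by strong acid and should survive pyridinium tosylate.

Step 9
Reactants: 13 tert-butyl 2-[(1R,2S,4R)-4-methyl-2-(3-oxopropyl)cyclohexyl]acetate
Product: 14 methyl 3-[(1S,2R,5R)-2-(2-tert-butoxy-2-oxoethyl)-5-methylcyclohexyl]propanoate
Conditions: I2, KOH, MeOH, 0 °C
Reagents that add atoms: methanol, CO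
Why: Direct oxidative esterification: the methyl hemiacetal of the aldehyde is oxidised by hypoiodite to the methyl ester; cold methanolic base does not transesterify the tert-butyl ester in the short reaction time.

Step 10
Reactants: 14 methyl 3-[(1S,2R,5R)-2-(2-tert-butoxy-2-oxoethyl)-5-methylcyclohexyl]propanoate
Product: 15 tert-butyl (4aS,6R,8aS)-6-methyl-2-oxodecahydronaphthalene-1-carboxylate (C1 epimers and enol)
Conditions: KOt-Bu, THF, 0 °C to rt; then 1 M HCl
Reagents that add atoms: none
Why: Dieckmann condensation under equilibrating conditions; only the enolate of the tert-butyl ester (C1) attacking the methyl ester (C2) is productive, because the tert-butyl ester carbonyl is too hindered to be the acceptor, and the stabilised β-keto ester enolate drives it. The trans relation of the two side chains makes the new ring A trans-fused.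

Step 11
Reactants: 15 tert-butyl (4aS,6R,8aS)-6-methyl-2-oxodecahydronaphthalene-1-carboxylate
Product: 16 tert-butyl (1R,4aS,6R,8aS)-1,6-dimethyl-2-oxodecahydronaphthalene-1-carboxylate
Conditions: NaH, THF, 0 °C; then MeI, 0 °C to rt
Reagents that add atoms: iodomethane, CI
Why: C-Alkylation of a cyclic β-keto ester enolate; iodomethane is expected to attack C1 along the axial trajectory, anti to the axial C8a–H and through a chair-like transition state, so the methyl becomes axial (down) and the ester equatorial. No angular substituent blocks that face.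

Step 12
Reactants: 16 tert-butyl (1R,4aS,6R,8aS)-1,6-dimethyl-2-oxodecahydronaphthalene-1-carboxylate
Product: 18 tert-butyl (1R,4aR,6R,8aS)-1,6-dimethyl-2-oxo-1,2,4a,5,6,7,8,8a-octahydronaphthalene-1-carboxylate, via trimethylsilyl enol ether 17 (not isolated)
Conditions: LiN(SiMe3)2, TMSCl, THF, −78 to 0 °C; then Pd(OAc)2 (10 mol %), O2 (1 atm), DMSO, rt
Reagents that add atoms: none
Why: Saegusa–Ito oxidation; C1 is quaternary, so the ketone can enolise only toward C3 and the alkene can form only at C3=C4.

Step 13
Reactants: 18 tert-butyl (1R,4aR,6R,8aS)-1,6-dimethyl-2-oxo-1,2,4a,5,6,7,8,8a-octahydronaphthalene-1-carboxylate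
Product: 19 tert-butyl (1R,3S,4S,4aS,6R,8aS)-3,4-epoxy-1,6-dimethyl-2-oxodecahydronaphthalene-1-carboxylate (oxirane on the face of the C8a hydrogen)
Conditions: t-BuOOH (in decane), DBU, CH2Cl2, 0 °C to rt
Reagents that add atoms: tert-butyl hydroperoxide, CC(C)(C)OO
Why: Weitz–Scheffer epoxidation; the peroxide anion should add to C4 along the axial trajectory, anti to the axial C4a–H, so the oxirane forms on the up face. A non-hydroxylic base is used to avoid retro-Claisen cleavage of the non-enolisable β-keto ester and to limit γ-deprotonation at C4a.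

Step 14
Reactants: 19 tert-butyl (1R,3S,4S,4aS,6R,8aS)-3,4-epoxy-1,6-dimethyl-2-oxodecahydronaphthalene-1-carboxylate
Product: 20 tert-butyl (1S,4R,4aS,6R,8aS)-4-hydroxy-1,6-dimethyl-1,4,4a,5,6,7,8,8a-octahydronaphthalene-1-carboxylate (C4 hydroxyl up, pseudo-axial)
Conditions: N2H4·H2O, AcOH (cat.), MeOH, 0 °C to rt
Reagents that add atoms: none
Why: Wharton transposition: the epoxy hydrazone opens to a vinyl diazene that loses N2, giving C2=C3 while the C4–O bond is never broken, so C4 keeps its configuration. The tert-butyl ester resists hydrazinolysis and pyrazolone formation.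

Step 15
Reactants: 20 tert-butyl (1S,4R,4aS,6R,8aS)-4-hydroxy-1,6-dimethyl-1,4,4a,5,6,7,8,8a-octahydronaphthalene-1-carboxylate
Product: 21 tert-butyl (1S,4R,4aS,6R,8aS)-1,6-dimethyl-4-[(pyridine-2-carbonyl)oxy]-1,4,4a,5,6,7,8,8a-octahydronaphthalene-1-carboxylate
Conditions: picolinic acid, DCC, DMAP (cat.), CH2Cl2, rt
Reagents that add atoms: pyridine-2-carboxylic acid, OC(=O)c1ccccn1
Why: Carbodiimide esterification of the secondary allylic alcohol with retention at C4; the picolinoxy group is installed because its chelation to magnesium favours γ-attack in step 17.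

Step 16
Reactants: 22 (E)-but-2-enal (crotonaldehyde)
Product: 23 (1E,3E)-1-iodopenta-1,3-diene
Conditions: CHI3, CrCl2, THF, 0 °C
Reagents that add atoms: iodoform, IC(I)I
Why: Takai olefination gives the (E)-vinyl iodide from the aldehyde and keeps the existing (E)-alkene; the volatile, light-sensitive iodide is used promptly.

Step 17
Reactants: 21 tert-butyl (1S,4R,4aS,6R,8aS)-1,6-dimethyl-4-[(pyridine-2-carbonyl)oxy]-1,4,4a,5,6,7,8,8a-octahydronaphthalene-1-carboxylate; 23 (1E,3E)-1-iodopenta-1,3-diene
Product: 26 tert-butyl (1R,2R,4aR,6R,8aS)-1,6-dimethyl-2-[(1E,3E)-penta-1,3-dien-1-yl]-1,2,4a,5,6,7,8,8a-octahydronaphthalene-1-carboxylate, via dienyllithium 24 (not isolated), via dienylmagnesium bromide 25 (not isolated)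
Conditions: 23, t-BuLi (2 equiv per iodide), Et2O, −78 °C; MgBr2·OEt2; CuBr·SMe2, THF, −40 °C; then 21, −40 to 0 °C
Reagents that add atoms: none
Why: Copper-mediated anti-SN2′ substitution of an allylic picolinate by an alkenyl Grignard-derived copper reagent: copper adds to C2 on the face opposite the pseudo-axial C4–O bond and reductive elimination transfers the dienyl group with retention of its geometry. This sets C2 (dienyl down, C2–H up) and moves the alkene to C3=C4; the hindered tert-butyl ester is not attacked at these temperatures.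

Step 18
Reactants: 26 tert-butyl (1R,2R,4aR,6R,8aS)-1,6-dimethyl-2-[(1E,3E)-penta-1,3-dien-1-yl]-1,2,4a,5,6,7,8,8a-octahydronaphthalene-1-carboxylate
Product: 27 [(1R,2R,4aR,6R,8aS)-1,6-dimethyl-2-[(1E,3E)-penta-1,3-dien-1-yl]-1,2,4a,5,6,7,8,8a-octahydronaphthalen-1-yl]methanol
Conditions: LiAlH4, THF, 0 °C to reflux
Reagents that add atoms: none
Why: Hydride reduction of the ester to the neopentyl alcohol; the hindered tert-butyl ester needs heating, and the unconjugated alkene and the diene are inert to the hydride.

Step 19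
Reactants: 27 [(1R,2R,4aR,6R,8aS)-1,6-dimethyl-2-[(1E,3E)-penta-1,3-dien-1-yl]-1,2,4a,5,6,7,8,8a-octahydronaphthalen-1-yl]methanol
Product: 28 (1R,2R,4aR,6R,8aS)-1,6-dimethyl-2-[(1E,3E)-penta-1,3-dien-1-yl]-1,2,4a,5,6,7,8,8a-octahydronaphthalene-1-carbaldehyde
Conditions: Dess–Martin periodinane, pyridine, CH2Cl2, 0 °C to rt
Reagents that add atoms: none
Why: Dess–Martin oxidation under buffered, non-acidic conditions; the aldehyde has no α-hydrogen and cannot epimerise.

Step 20
Reactants: 28 (1R,2R,4aR,6R,8aS)-1,6-dimethyl-2-[(1E,3E)-penta-1,3-dien-1-yl]-1,2,4a,5,6,7,8,8a-octahydronaphthalene-1-carbaldehyde; 29 S-tert-butyl ethanethioate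
Product: 30 S-tert-butyl 3-hydroxy-3-[(1R,2R,4aR,6R,8aS)-1,6-dimethyl-2-[(1E,3E)-penta-1,3-dien-1-yl]-1,2,4a,5,6,7,8,8a-octahydronaphthalen-1-yl]propanethioate (carbinol epimers)
Conditions: 29, LiN(i-Pr)2, THF, −78 °C; then 28, −78 °C; aq. NH4Cl
Reagents that add atoms: none
Why: Aldol addition of the thioester lithium enolate to the non-enolisable aldehyde; the new carbinol centre is oxidised away in step 21, so its configuration does not matter.

Step 21
Reactants: 30 S-tert-butyl 3-hydroxy-3-[(1R,2R,4aR,6R,8aS)-1,6-dimethyl-2-[(1E,3E)-penta-1,3-dien-1-yl]-1,2,4a,5,6,7,8,8a-octahydronaphthalen-1-yl]propanethioate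
Product: 31 S-tert-butyl 3-oxo-3-[(1R,2R,4aR,6R,8aS)-1,6-dimethyl-2-[(1E,3E)-penta-1,3-dien-1-yl]-1,2,4a,5,6,7,8,8a-octahydronaphthalen-1-yl]propanethioate
Conditions: Dess–Martin periodinane, pyridine, CH2Cl2, rt
Reagents that add atoms: none
Why: Dess–Martin oxidation of the β-hydroxy thioester to the β-keto thioester without touching the alkenes.

Step 22
Reactants: 31 S-tert-butyl 3-oxo-3-[(1R,2R,4aR,6R,8aS)-1,6-dimethyl-2-[(1E,3E)-penta-1,3-dien-1-yl]-1,2,4a,5,6,7,8,8a-octahydronaphthalen-1-yl]propanethioate; 32 methyl L-threoninate hydrochloride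
Product: 33 methyl (2S,3R)-3-hydroxy-2-{3-oxo-3-[(1R,2R,4aR,6R,8aS)-1,6-dimethyl-2-[(1E,3E)-penta-1,3-dien-1-yl]-1,2,4a,5,6,7,8,8a-octahydronaphthalen-1-yl]propanamido}butanoate
Conditions: 32, AgO2CCF3, Et3N, THF, 0 °C to rt
Reagents that add atoms: none
Why: Silver-promoted aminolysis of the thioester: the thiophilic silver ion activates the C–S bond and the amine, far more nucleophilic than the secondary hydroxyl, forms the amide under conditions too mild to enolise the amino ester.

Step 23
Reactants: 33 methyl (2S,3R)-3-hydroxy-2-{3-oxo-3-[(1R,2R,4aR,6R,8aS)-1,6-dimethyl-2-[(1E,3E)-penta-1,3-dien-1-yl]-1,2,4a,5,6,7,8,8a-octahydronaphthalen-1-yl]propanamido}butanoate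
Product: 34 (5S)-3-{[(1R,2R,4aR,6R,8aS)-1,6-dimethyl-2-[(1E,3E)-penta-1,3-dien-1-yl]-1,2,4a,5,6,7,8,8a-octahydronaphthalen-1-yl]carbonyl}-4-hydroxy-5-[(1R)-1-hydroxyethyl]-1,5-dihydro-2H-pyrrol-2-one
Conditions: KOt-Bu, t-BuOH–THF, rt, short reaction time; then 1 M HCl to pH 2–3
Reagents that add atoms: none
Why: Lacey–Dieckmann cyclisation: the doubly activated methylene attacks the methyl ester and the tetramate anion formed is no longer prone to deprotonation at C5′. Both threonine-derived centres are carried through unchanged if the contact time with base is short.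

## Compound list

1 | (S)-(−)-pulegone, (5S)-5-methyl-2-(propan-2-ylidene)cyclohexan-1-one | C[C@H]1CCC(=C(C)C)C(=O)C1 | starting material
2 | pulegone oxide, (6S)-2,2,6-trimethyl-1-oxaspiro[2.5]octan-4-one (epimers at the spiro carbon) | C[C@H]1CCC2(OC2(C)C)C(=O)C1 | intermediate
3 | (5S)-5-methyl-2-(phenylsulfanyl)cyclohexan-1-one (C2 epimers) | C[C@H]1CCC(Sc2ccccc2)C(=O)C1 | intermediate
4 | (5S)-2-(benzenesulfinyl)-5-methylcyclohexan-1-one (diastereomers) | C[C@H]1CCC(S(=O)c2ccccc2)C(=O)C1 | intermediate
5 | (5S)-5-methylcyclohex-2-en-1-one | O=C1C=CC[C@H](C)C1 | intermediate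
6 | 2-(2-bromoethyl)-1,3-dioxolane | BrCCC1OCCO1 | starting material
7 | [2-(1,3-dioxolan-2-yl)ethyl]magnesium bromide | Br[Mg]CCC1OCCO1 | intermediate
8 | tert-butyl bromoacetate | CC(C)(C)OC(=O)CBr | starting material
9 | bromomagnesium (3S,5S)-3-[2-(1,3-dioxolan-2-yl)ethyl]-5-methylcyclohex-1-en-1-olate | O1CCOC1CC[C@H]2C[C@H](C)CC(O[Mg]Br)=C2 | intermediate
10 | tert-butyl 2-[(1R,2S,4S)-2-[2-(1,3-dioxolan-2-yl)ethyl]-4-methyl-6-oxocyclohexyl]acetate | O1CCOC1CC[C@H]2C[C@H](C)CC(=O)[C@@H]2CC(=O)OC(C)(C)C | intermediate
11 | tert-butyl 2-[(1R,2S,4S)-2-[2-(1,3-dioxolan-2-yl)ethyl]-4-methyl-6-(2-tosylhydrazinylidene)cyclohexyl]acetate | O1CCOC1CC[C@H]2C[C@H](C)CC(=NNS(=O)(=O)c3ccc(C)cc3)[C@@H]2CC(=O)OC(C)(C)C | intermediate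
12 | tert-butyl 2-[(1R,2S,4R)-2-[2-(1,3-dioxolan-2-yl)ethyl]-4-methylcyclohexyl]acetate | O1CCOC1CC[C@H]2C[C@H](C)CC[C@@H]2CC(=O)OC(C)(C)C | intermediate
13 | tert-butyl 2-[(1R,2S,4R)-4-methyl-2-(3-oxopropyl)cyclohexyl]acetate | O=CCC[C@H]2C[C@H](C)CC[C@@H]2CC(=O)OC(C)(C)C | intermediate
14 | methyl 3-[(1S,2R,5R)-2-(2-tert-butoxy-2-oxoethyl)-5-methylcyclohexyl]propanoate | COC(=O)CC[C@H]2C[C@H](C)CC[C@@H]2CC(=O)OC(C)(C)C | intermediate
15 | tert-butyl (4aS,6R,8aS)-6-methyl-2-oxodecahydronaphthalene-1-carboxylate (C1 epimers and enol) | O=C1CC[C@H]2C[C@H](C)CC[C@@H]2C1C(=O)OC(C)(C)C | intermediate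
16 | tert-butyl (1R,4aS,6R,8aS)-1,6-dimethyl-2-oxodecahydronaphthalene-1-carboxylate | O=C1CC[C@H]2C[C@H](C)CC[C@@H]2[C@@]1(C)C(=O)OC(C)(C)C | intermediate
17 | tert-butyl (1R,4aR,6R,8aS)-1,6-dimethyl-2-[(trimethylsilyl)oxy]-1,4,4a,5,6,7,8,8a-octahydronaphthalene-1-carboxylate | C[Si](C)(C)OC1=CC[C@H]2C[C@H](C)CC[C@@H]2[C@@]1(C)C(=O)OC(C)(C)C | intermediate
18 | tert-butyl (1R,4aR,6R,8aS)-1,6-dimethyl-2-oxo-1,2,4a,5,6,7,8,8a-octahydronaphthalene-1-carboxylate | O=C1C=C[C@H]2C[C@H](C)CC[C@@H]2[C@@]1(C)C(=O)OC(C)(C)C | intermediate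
19 | tert-butyl (1R,3S,4S,4aS,6R,8aS)-3,4-epoxy-1,6-dimethyl-2-oxodecahydronaphthalene-1-carboxylate | O=C1[C@H]3O[C@H]3[C@H]2C[C@H](C)CC[C@@H]2[C@@]1(C)C(=O)OC(C)(C)C | intermediate
20 | tert-butyl (1S,4R,4aS,6R,8aS)-4-hydroxy-1,6-dimethyl-1,4,4a,5,6,7,8,8a-octahydronaphthalene-1-carboxylate | C1=C[C@@H](O)[C@H]2C[C@H](C)CC[C@@H]2[C@@]1(C)C(=O)OC(C)(C)C | intermediate
21 | tert-butyl (1S,4R,4aS,6R,8aS)-1,6-dimethyl-4-[(pyridine-2-carbonyl)oxy]-1,4,4a,5,6,7,8,8a-octahydronaphthalene-1-carboxylate | C1=C[C@@H](OC(=O)c3ccccn3)[C@H]2C[C@H](C)CC[C@@H]2[C@@]1(C)C(=O)OC(C)(C)C | intermediate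
22 | (E)-but-2-enal (crotonaldehyde) | C/C=C/C=O | starting material
23 | (1E,3E)-1-iodopenta-1,3-diene | C/C=C/C=C/I | intermediate
24 | (1E,3E)-penta-1,3-dien-1-yllithium | C/C=C/C=C/[Li] | intermediate
25 | (1E,3E)-penta-1,3-dien-1-ylmagnesium bromide | C/C=C/C=C/[Mg]Br | intermediate
26 | tert-butyl (1R,2R,4aR,6R,8aS)-1,6-dimethyl-2-[(1E,3E)-penta-1,3-dien-1-yl]-1,2,4a,5,6,7,8,8a-octahydronaphthalene-1-carboxylate | C/C=C/C=C/[C@@H]1C=C[C@H]2C[C@H](C)CC[C@@H]2[C@@]1(C)C(=O)OC(C)(C)C | intermediate
27 | [(1R,2R,4aR,6R,8aS)-1,6-dimethyl-2-[(1E,3E)-penta-1,3-dien-1-yl]-1,2,4a,5,6,7,8,8a-octahydronaphthalen-1-yl]methanol | C/C=C/C=C/[C@@H]1C=C[C@H]2C[C@H](C)CC[C@@H]2[C@@]1(C)CO | intermediate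
28 | (1R,2R,4aR,6R,8aS)-1,6-dimethyl-2-[(1E,3E)-penta-1,3-dien-1-yl]-1,2,4a,5,6,7,8,8a-octahydronaphthalene-1-carbaldehyde | C/C=C/C=C/[C@@H]1C=C[C@H]2C[C@H](C)CC[C@@H]2[C@@]1(C)C=O | intermediate
29 | S-tert-butyl ethanethioate | CC(=O)SC(C)(C)C | starting material
30 | S-tert-butyl 3-hydroxy-3-[(1R,2R,4aR,6R,8aS)-1,6-dimethyl-2-[(1E,3E)-penta-1,3-dien-1-yl]-1,2,4a,5,6,7,8,8a-octahydronaphthalen-1-yl]propanethioate (carbinol epimers) | C/C=C/C=C/[C@@H]1C=C[C@H]2C[C@H](C)CC[C@@H]2[C@@]1(C)C(O)CC(=O)SC(C)(C)C | intermediate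
31 | S-tert-butyl 3-oxo-3-[(1R,2R,4aR,6R,8aS)-1,6-dimethyl-2-[(1E,3E)-penta-1,3-dien-1-yl]-1,2,4a,5,6,7,8,8a-octahydronaphthalen-1-yl]propanethioate | C/C=C/C=C/[C@@H]1C=C[C@H]2C[C@H](C)CC[C@@H]2[C@@]1(C)C(=O)CC(=O)SC(C)(C)C | intermediate
32 | methyl L-threoninate hydrochloride, methyl (2S,3R)-2-amino-3-hydroxybutanoate hydrochloride | C[C@@H](O)[C@H](N)C(=O)OC.Cl | starting material
33 | methyl (2S,3R)-3-hydroxy-2-{3-oxo-3-[(1R,2R,4aR,6R,8aS)-1,6-dimethyl-2-[(1E,3E)-penta-1,3-dien-1-yl]-1,2,4a,5,6,7,8,8a-octahydronaphthalen-1-yl]propanamido}butanoate | C/C=C/C=C/[C@@H]1C=C[C@H]2C[C@H](C)CC[C@@H]2[C@@]1(C)C(=O)CC(=O)N[C@@H]([C@@H](C)O)C(=O)OC | intermediate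
34 | (5S)-3-{[(1R,2R,4aR,6R,8aS)-1,6-dimethyl-2-[(1E,3E)-penta-1,3-dien-1-yl]-1,2,4a,5,6,7,8,8a-octahydronaphthalen-1-yl]carbonyl}-4-hydroxy-5-[(1R)-1-hydroxyethyl]-1,5-dihydro-2H-pyrrol-2-one | C/C=C/C=C/[C@@H]1C=C[C@H]2C[C@H](C)CC[C@@H]2[C@@]1(C)C(=O)C1=C(O)[C@H]([C@@H](C)O)NC1=O | target

## Step count and least certain steps

Total: 23 steps. Longest linear sequence: 21 steps (steps 1–3, 5–15 and 17–23); steps 4 and 16 prepare the two organometallic partners.

**Step 5 (key step).** The most likely failure is slow alkylation of the magnesium enolate. Proton transfer between enolate and product would then scramble the enolate position, cause double alkylation, or simply return the unalkylated conjugate adduct. The fallback separates the two events. It sets out from 5 and 7 and returns at 10. The copper-catalysed addition is run with TMSCl present, so that the enolate is silylated as it forms and {[(3S,5S)-3-[2-(1,3-dioxolan-2-yl)ethyl]-5-methylcyclohex-1-en-1-yl]oxy}trimethylsilane F1 is isolated. MeLi in THF then releases the regiodefined lithium (3S,5S)-3-[2-(1,3-dioxolan-2-yl)ethyl]-5-methylcyclohex-1-en-1-olate F2, a more reactive and better-behaved nucleophile, which is alkylated with 8 in THF–HMPA to give 10.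

**Step 17.** The copper must bond to C2 next to the quaternary C1 and on the face of its axial methyl. Direct substitution at the less hindered C4, or no reaction, may therefore compete with the γ-pathway. The fallback sets C2 by hydrogen delivery instead of C–C bond formation. It sets out from 20 and returns at 26.
- MnO2 oxidises 20 to tert-butyl (1S,4aS,6R,8aS)-1,6-dimethyl-4-oxo-1,4,4a,5,6,7,8,8a-octahydronaphthalene-1-carboxylate F3.
- The copper reagent from 25 and CuBr·SMe2 adds 1,4 in the presence of TMSCl, on the face away from the axial methyl, to give tert-butyl (1R,2S,4aS,6R,8aS)-1,6-dimethyl-2-[(1E,3E)-penta-1,3-dien-1-yl]-4-[(trimethylsilyl)oxy]-1,2,4a,5,6,7,8,8a-octahydronaphthalene-1-carboxylate F4. Its C2 configuration is immaterial.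
- Saegusa–Ito oxidation gives tert-butyl (1R,4aS,6R,8aS)-1,6-dimethyl-4-oxo-2-[(1E,3E)-penta-1,3-dien-1-yl]-1,4,4a,5,6,7,8,8a-octahydronaphthalene-1-carboxylate F5.
- Luche reduction (NaBH4, CeCl3·7H2O) delivers hydride axially and gives the equatorial alcohol tert-butyl (1R,4R,4aS,6R,8aS)-4-hydroxy-1,6-dimethyl-2-[(1E,3E)-penta-1,3-dien-1-yl]-1,4,4a,5,6,7,8,8a-octahydronaphthalene-1-carboxylate F6.
- A Mitsunobu reaction with 2-nitrobenzenesulfonylhydrazide (PPh3, DEAD) inverts C4. The allylic diazene formed on warming loses N2 in a sigmatropic shift that delivers hydrogen to C2 on the up face and moves the alkene to C3=C4, giving 26.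

**Step 14.** Hydrazone formation at the C2 carbonyl, flanked by the quaternary C1 and the oxirane, may be slow. Opening of the epoxide by hydrazine or cleavage of the β-keto ester could then overtake the transposition. The fallback replaces the hydrazone by a radical fragmentation. It sets out from 19 and returns at 20. NaBH4 reduces the ketone to tert-butyl (1R,4aS,6R,8aS)-3,4-epoxy-2-hydroxy-1,6-dimethyldecahydronaphthalene-1-carboxylate F7 (oxirane as in 19, either C2 epimer). 1,1′-Thiocarbonyldiimidazole with DMAP converts it into its O-(1H-imidazole-1-carbothioate) F8. Bu3SnH with AIBN then generates the C2 radical, which opens the oxirane to the C4 alkoxy radical and so gives 20 with the C4–O bond untouched (Barton–McCombie-type fragmentation).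

**Step 11.** Facial selectivity may be insufficient if equatorial attack on the flat, early-transition-state enolate competes, and some O-methylation is possible. The fallback moves the control from the ring to an auxiliary. It sets out from 15 and returns at 16. Condensation of 15 with L-valine tert-butyl ester gives the enamino ester tert-butyl (4aS,6R,8aS)-2-{[(2S)-1-tert-butoxy-3-methyl-1-oxobutan-2-yl]amino}-6-methyl-3,4,4a,5,6,7,8,8a-octahydronaphthalene-1-carboxylate F9. Its lithium salt (LiN(i-Pr)2) is methylated with MeI, the auxiliary enantiomer and the solvent (toluene–HMPA or THF) being chosen so that the chelated aza-enolate reinforces attack from the down face. This gives tert-butyl (1R,4aS,6R,8aS)-2-{[(2S)-1-tert-butoxy-3-methyl-1-oxobutan-2-yl]imino}-1,6-dimethyldecahydronaphthalene-1-carboxylate F10, and mild aqueous acid hydrolyses the imine to 16.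

**Step 23.** A secondary amide closes slowly, because the reactive rotamer is the minor one. The threonine ester may therefore enolise and epimerise at C5′, or eliminate water, before the ring forms. The fallback uses a tertiary amide, which cyclises much faster. It sets out from 31 and 32 and returns at 34. Reductive amination of 32 with 2,4-dimethoxybenzaldehyde (Et3N, then NaBH4) gives methyl (2S,3R)-2-{[(2,4-dimethoxyphenyl)methyl]amino}-3-hydroxybutanoate F11. Silver-promoted aminolysis of 31 with F11 gives the N-(2,4-dimethoxybenzyl) β-keto amide F12. KOt-Bu in t-BuOH closes it to the N-(2,4-dimethoxybenzyl) tetramic acid F13. Brief treatment with CF3CO2H in CH2Cl2 at 0 °C with a cation scavenger removes the benzyl group to give 34; the exposure is kept short because the diene is acid-sensitive.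

## Further compounds

F1 | step 5 | {[(3S,5S)-3-[2-(1,3-dioxolan-2-yl)ethyl]-5-methylcyclohex-1-en-1-yl]oxy}trimethylsilane | O1CCOC1CC[C@H]2C[C@H](C)CC(O[Si](C)(C)C)=C2
F2 | step 5 | lithium (3S,5S)-3-[2-(1,3-dioxolan-2-yl)ethyl]-5-methylcyclohex-1-en-1-olate | O1CCOC1CC[C@H]2C[C@H](C)CC(O[Li])=C2
F3 | step 17 | tert-butyl (1S,4aS,6R,8aS)-1,6-dimethyl-4-oxo-1,4,4a,5,6,7,8,8a-octahydronaphthalene-1-carboxylate | C1=CC(=O)[C@H]2C[C@H](C)CC[C@@H]2[C@@]1(C)C(=O)OC(C)(C)C
F4 | step 17 | tert-butyl (1R,2S,4aS,6R,8aS)-1,6-dimethyl-2-[(1E,3E)-penta-1,3-dien-1-yl]-4-[(trimethylsilyl)oxy]-1,2,4a,5,6,7,8,8a-octahydronaphthalene-1-carboxylate | C/C=C/C=C/[C@H]1C=C(O[Si](C)(C)C)[C@H]2C[C@H](C)CC[C@@H]2[C@@]1(C)C(=O)OC(C)(C)C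
F5 | step 17 | tert-butyl (1R,4aS,6R,8aS)-1,6-dimethyl-4-oxo-2-[(1E,3E)-penta-1,3-dien-1-yl]-1,4,4a,5,6,7,8,8a-octahydronaphthalene-1-carboxylate | C/C=C/C=C/C1=CC(=O)[C@H]2C[C@H](C)CC[C@@H]2[C@@]1(C)C(=O)OC(C)(C)C
F6 | step 17 | tert-butyl (1R,4R,4aS,6R,8aS)-4-hydroxy-1,6-dimethyl-2-[(1E,3E)-penta-1,3-dien-1-yl]-1,4,4a,5,6,7,8,8a-octahydronaphthalene-1-carboxylate | C/C=C/C=C/C1=C[C@H](O)[C@H]2C[C@H](C)CC[C@@H]2[C@@]1(C)C(=O)OC(C)(C)C
F7 | step 14 | tert-butyl (1R,4aS,6R,8aS)-3,4-epoxy-2-hydroxy-1,6-dimethyldecahydronaphthalene-1-carboxylate (oxirane as in 19, C2 epimers) | OC1[C@H]3O[C@H]3[C@H]2C[C@H](C)CC[C@@H]2[C@@]1(C)C(=O)OC(C)(C)C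
F8 | step 14 | O-[(1R,4aS,6R,8aS)-1-(tert-butoxycarbonyl)-3,4-epoxy-1,6-dimethyldecahydronaphthalen-2-yl] 1H-imidazole-1-carbothioate | S=C(OC1[C@H]3O[C@H]3[C@H]2C[C@H](C)CC[C@@H]2[C@@]1(C)C(=O)OC(C)(C)C)n1ccnc1
F9 | step 11 | tert-butyl (4aS,6R,8aS)-2-{[(2S)-1-tert-butoxy-3-methyl-1-oxobutan-2-yl]amino}-6-methyl-3,4,4a,5,6,7,8,8a-octahydronaphthalene-1-carboxylate | C1(N[C@@H](C(C)C)C(=O)OC(C)(C)C)CC[C@H]2C[C@H](C)CC[C@@H]2C=1C(=O)OC(C)(C)C
F10 | step 11 | tert-butyl (1R,4aS,6R,8aS)-2-{[(2S)-1-tert-butoxy-3-methyl-1-oxobutan-2-yl]imino}-1,6-dimethyldecahydronaphthalene-1-carboxylate | CC(C)[C@H](N=C1CC[C@H]2C[C@H](C)CC[C@@H]2[C@@]1(C)C(=O)OC(C)(C)C)C(=O)OC(C)(C)C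
F11 | step 23 | methyl (2S,3R)-2-{[(2,4-dimethoxyphenyl)methyl]amino}-3-hydroxybutanoate | COc1ccc(CN[C@@H]([C@@H](C)O)C(=O)OC)c(OC)c1
F12 | step 23 | methyl (2S,3R)-2-{[(2,4-dimethoxyphenyl)methyl]{3-oxo-3-[(1R,2R,4aR,6R,8aS)-1,6-dimethyl-2-[(1E,3E)-penta-1,3-dien-1-yl]-1,2,4a,5,6,7,8,8a-octahydronaphthalen-1-yl]propanoyl}amino}-3-hydroxybutanoate | C/C=C/C=C/[C@@H]1C=C[C@H]2C[C@H](C)CC[C@@H]2[C@@]1(C)C(=O)CC(=O)N(Cc1ccc(OC)cc1OC)[C@@H]([C@@H](C)O)C(=O)OC
F13 | step 23 | (5S)-1-[(2,4-dimethoxyphenyl)methyl]-3-{[(1R,2R,4aR,6R,8aS)-1,6-dimethyl-2-[(1E,3E)-penta-1,3-dien-1-yl]-1,2,4a,5,6,7,8,8a-octahydronaphthalen-1-yl]carbonyl}-4-hydroxy-5-[(1R)-1-hydroxyethyl]-1,5-dihydro-2H-pyrrol-2-one | C/C=C/C=C/[C@@H]1C=C[C@H]2C[C@H](C)CC[C@@H]2[C@@]1(C)C(=O)C1=C(O)[C@H]([C@@H](C)O)N(Cc2ccc(OC)cc2OC)C1=O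
A1 | alternative 1 | methyl (1R,2R,4aS,6S,8aS)-2-{[(4-methoxyphenyl)methoxy]methyl}-1,6-dimethyl-4-oxo-1,2,3,4,4a,5,6,8a-octahydronaphthalene-1-carboxylate | COc1ccc(COC[C@@H]2CC(=O)[C@H]3C[C@H](C)C=C[C@@H]3[C@@]2(C)C(=O)OC)cc1
A2 | alternative 1 | methyl (2R,3R)-3-{[(4-methoxyphenyl)methoxy]methyl}-2-methyl-5-oxo-2-[(1E,3E)-penta-1,3-dien-1-yl]hept-6-enoate | C=CC(=O)C[C@@H](COCc1ccc(OC)cc1)[C@](C)(C(=O)OC)/C=C/C=C/C
A3 | alternative 2 | [(1R,2R,6R,8aS)-4-{[tert-butyl(dimethyl)silyl]oxy}-1-formyl-1,6-dimethyl-1,2,3,5,6,7,8,8a-octahydronaphthalen-2-yl]methyl acetate | CC(=O)OC[C@@H]1CC(O[Si](C)(C)C(C)(C)C)=C2C[C@H](C)CC[C@@H]2[C@@]1(C)C=O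
A4 | alternative 2 | tert-butyl(dimethyl){[1-((5R)-5-methylcyclohex-1-en-1-yl)ethenyl]oxy}silane | C=C(O[Si](C)(C)C(C)(C)C)C1=CCC[C@@H](C)C1
A5 | alternative 2 | (2E)-3-formylbut-2-en-1-yl acetate | CC(=O)OC/C=C(\C)C=O
A6 | alternative 3 | methyl (1S,4aS,6R,8aS)-1,6-dimethyl-4-oxo-1,4,4a,5,6,7,8,8a-octahydronaphthalene-1-carboxylate | C1=CC(=O)[C@H]2C[C@H](C)CC[C@@H]2[C@@]1(C)C(=O)OC
A7 | alternative 3 | methyl 1-methyl-4-oxocyclohexa-2,5-diene-1-carboxylate | COC(=O)C1(C)C=CC(=O)C=C1
A8 | alternative 3 | [(3R)-4-chloro-3-methylbutyl]zinc iodide | ClC[C@H](C)CC[Zn]I
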